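**Assumptions (one line each)**
- Commercial (−)-sclareol is the natural enantiomer. Its ring A (5S, 10β-Me) matches the target once OH replaces C9 at C10 with retention.
- The HWE step gives E:Z of about 5:1, and the Z isomer is removed by chromatography.

**Retrosynthesis**
- The C11–C12 bond is formed by allylic sulfone alkylation followed by reductive desulfonylation. The two partners are cyclofarnesyl-type bromide **8** and (E,E)-8-sulfonylgeranyl TBS ether **13**.
- Bromide **8** comes from hydroxy ketone **4** by HWE olefination (E), DIBAL reduction and bromination.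
- Ketone **4** comes from sclareol. First the side chain is cut to a methyl ketone. Then ring B is removed by photochemical C8–C9 β-scission and C9–C10 Hock cleavage, which installs the C10 tertiary OH with retention. The C5 and C10 stereocenters both come from sclareol's ring A, and no ring is formed.

---

**Step 1**
Reactants: 1 (−)-sclareol
Product: 2 8α-hydroxy-14,15-dinorlabdan-13-one (methyl ketone)
Conditions: KMnO4, MgSO4, acetone/H2O, 0 °C→rt; NaHSO3 work-up
Reagents that add atoms: KMnO4 ([K+].[O-][Mn](=O)(=O)=O), H2O (O)
Why: Oxidative cleavage of the vinyl carbinol (diol, α-hydroxy acid, decarboxylative oxidation) gives the methyl ketone. Ring A and C8 are untouched, so the C5 and C10 stereocenters are carried over.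

**Step 2**
Reactants: 2
Product: 4 (4-[(1S,2S)-2-hydroxy-2,6,6-trimethylcyclohexyl]butan-2-one), via in-situ hydroperoxide 3; the by-product is 4-oxopentanal
Conditions: (i) CeCl3 (10 mol %), n-Bu4NCl (10 mol %), MeCN, O2 (1 atm), 390 nm LEDs, 25 °C, 16 h; (ii) p-TsOH·H2O (10 mol %), MeCN/H2O 9:1, 0→25 °C, 2 h; (iii) PPh3 (1.2 equiv), 30 min
Reagents that add atoms: O2 (O=O), H2O (O)
Why: Proposed new method: Ce(IV)–alkoxide LMCT gives the equatorial 8α-alkoxy radical, which is trans to C20 and so cannot do 1,5-HAT. It undergoes β-scission of C8–C9 to the C8 methyl ketone and a secondary C9 radical. O2 traps this radical to give secondary hydroperoxide 3 (C9 epimers), and acid then triggers a Hock/Criegee fragmentation in which tertiary C10 migrates to oxygen with retention. The result is a C10–OH (Me axial, OH equatorial, as in the target) plus the C9 aldehyde, and C5 is never touched. The closest known reactions are Ce-LMCT deconstructive oxygenation of cycloalkanols and Hock cleavage. The novelty is applying the two in sequence to cleave a fused decalol twice and set a tertiary carbinol stereocenter by retentive migration.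

**Step 3**
Reactants: 4 hydroxy ketone; 5 triethyl phosphonoacetate
Product: 6 ethyl (2E)-5-[(1S,2S)-2-hydroxy-2,6,6-trimethylcyclohexyl]-3-methylpent-2-enoate
Conditions: 5, NaH (2.5 equiv), THF, 0 °C→60 °C; chromatographic removal of Z isomer
Reagents that add atoms: none (5 is a numbered reactant)
Why: Horner–Wadsworth–Emmons olefination of the methyl ketone sets the trisubstituted C8=C9 alkene, E-selective, and supplies C9 and C11. The tertiary alkoxide is inert and cannot lactonise (8-membered ring across an E-alkene).

**Step 4**
Reactants: 6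
Product: 7 (2E)-5-[(1S,2S)-2-hydroxy-2,6,6-trimethylcyclohexyl]-3-methylpent-2-en-1-ol
Conditions: DIBAL-H (2.5 equiv), CH2Cl2, −78→0 °C
Reagents that add atoms: none (hydride only)
Why: DIBAL reduces the ester to the allylic alcohol (C11H2OH) without touching the alkene or the stereocenters.

**Step 5**
Reactants: 7
Product: 8 (1S,2S)-2-[(3E)-5-bromo-3-methylpent-3-en-1-yl]-1,3,3-trimethylcyclohexan-1-ol
Conditions: MsCl, Et3N, THF, −40 °C; then LiBr, 0 °C
Reagents that add atoms: LiBr ([Li+].[Br-])
Why: The primary allylic alcohol is mesylated and displaced by bromide (SN2, no allylic transposition). The hindered tertiary C10–OH does not react at −40 °C.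

**Step 6**
Reactants: 9 geraniol
Product: 10 geranyl TBS ether
Conditions: TBSCl, imidazole, DMF, 25 °C
Reagents that add atoms: TBSCl (CC(C)(C)[Si](C)(C)Cl)
Why: Standard silylation of the primary alcohol so that the allylic sulfone can later be deprotonated.

**Step 7**
Reactants: 10
Product: 11 (2E,6E)-8-hydroxygeranyl TBS ether
Conditions: SeO2 (5 mol %), TBHP (3 equiv), CH2Cl2, 0→25 °C
Reagents that add atoms: TBHP (CC(C)(C)OO)
Why: Umbreit–Sharpless allylic oxidation occurs selectively at the E-methyl of the terminal trisubstituted alkene, which sets the C12 handle with the correct geometry.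

**Step 8**
Reactants: 11
Product: 12 (2E,6E)-8-bromogeranyl TBS ether
Conditions: CBr4, PPh3, CH2Cl2, 0 °C
Reagents that add atoms: CBr4 (BrC(Br)(Br)Br)
Why: Appel bromination is SN2 at the primary allylic carbon and keeps both alkenes intact.

**Step 9**
Reactants: 12
Product: 13 (2E,6E)-8-(phenylsulfonyl)geranyl TBS ether
Conditions: PhSO2Na, DMF, 25 °C
Reagents that add atoms: PhSO2Na ([Na+].[O-]S(=O)c1ccccc1)
Why: SN2 displacement of the allylic bromide gives the allylic sulfone, a stabilised pronucleophile for Biellmann-type alkylation.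

**Step 10**
Reactants: 8 allylic bromide; 13 sulfone
Product: 14 coupled allylic sulfone (C12 epimeric mixture)
Conditions: 13 (2.3 equiv) + n-BuLi (2.3 equiv), THF, −78 °C; add HMPA, then 8; −78→−40 °C
Reagents that add atoms: none (n-BuLi only deprotonates)
Why: The sulfone carbanion alkylates at its α-carbon with the primary allylic bromide (SN2, alkene geometries retained) to form the C11–C12 bond. The extra equivalent of anion covers the free tertiary OH.

**Step 11**
Reactants: 14
Product: 15 TBS-protected target
Conditions: PdCl2(dppp) (10 mol %), LiBHEt3 (5 equiv), THF, 0→25 °C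
Reagents that add atoms: none (hydride only)
Why: Pd-catalysed hydride hydrogenolysis of the allylic C–SO2Ph bond through a π-allyl complex gives the trisubstituted E-alkene and removes the C12 stereocenter. The other alkenes, the TBS ether and the tertiary alcohol survive.

**Step 12**
Reactants: 15
Product: 16 preluffariellolide A
Conditions: TBAF, THF, 0→25 °C
Reagents that add atoms: none
Why: Fluoride removes the primary silyl ether and leaves the tertiary alcohol and all three E-alkenes unchanged.

---

**Compound list**

| # | Name | SMILES | Role |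
|---|---|---|---|
| 1 | (−)-sclareol | C=C[C@](C)(O)CC[C@@H]1[C@@]2(C)CCCC(C)(C)[C@@H]2CC[C@@]1(C)O | starting material |
| 2 | 8α-hydroxy-14,15-dinorlabdan-13-one | CC(=O)CC[C@@H]1[C@@]2(C)CCCC(C)(C)[C@@H]2CC[C@@]1(C)O | intermediate |
| 3 | C9-hydroperoxy seco-ketone (C9 epimers, in situ) | CC(=O)CC[C@H]1C(C)(C)CCC[C@]1(C)C(OO)CCC(C)=O | intermediate |
| 4 | 4-[(1S,2S)-2-hydroxy-2,6,6-trimethylcyclohexyl]butan-2-one | CC(=O)CC[C@H]1C(C)(C)CCC[C@]1(C)O | intermediate |
| 5 | triethyl phosphonoacetate | CCOC(=O)CP(=O)(OCC)OCC | starting material |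
| 6 | ethyl (2E)-5-[(1S,2S)-2-hydroxy-2,6,6-trimethylcyclohexyl]-3-methylpent-2-enoate | CCOC(=O)/C=C(\C)CC[C@H]1C(C)(C)CCC[C@]1(C)O | intermediate |
| 7 | (2E)-5-[(1S,2S)-2-hydroxy-2,6,6-trimethylcyclohexyl]-3-methylpent-2-en-1-ol | OC/C=C(\C)CC[C@H]1C(C)(C)CCC[C@]1(C)O | intermediate |
| 8 | (1S,2S)-2-[(3E)-5-bromo-3-methylpent-3-en-1-yl]-1,3,3-trimethylcyclohexan-1-ol | BrC/C=C(\C)CC[C@H]1C(C)(C)CCC[C@]1(C)O | intermediate |
| 9 | geraniol | CC(C)=CCC/C(C)=C/CO | starting material |
| 10 | geranyl TBS ether | CC(C)=CCC/C(C)=C/CO[Si](C)(C)C(C)(C)C | intermediate |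
| 11 | (2E,6E)-8-hydroxygeranyl TBS ether | OC/C(C)=C/CC/C(C)=C/CO[Si](C)(C)C(C)(C)C | intermediate |
| 12 | (2E,6E)-8-bromogeranyl TBS ether | BrC/C(C)=C/CC/C(C)=C/CO[Si](C)(C)C(C)(C)C | intermediate |
| 13 | (2E,6E)-8-(phenylsulfonyl)geranyl TBS ether | O=S(=O)(C/C(C)=C/CC/C(C)=C/CO[Si](C)(C)C(C)(C)C)c1ccccc1 | intermediate |
| 14 | coupled allylic sulfone (C12 epimers) | CC(C)(C)[Si](C)(C)OC/C=C(\C)CC/C=C(\C)C(S(=O)(=O)c1ccccc1)C/C=C(\C)CC[C@H]1C(C)(C)CCC[C@]1(C)O | intermediate |
| 15 | TBS ether of target | CC(C)(C)[Si](C)(C)OC/C=C(\C)CC/C=C(\C)CC/C=C(\C)CC[C@H]1C(C)(C)CCC[C@]1(C)O | intermediate |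
| 16 | preluffariellolide A | C/C(=C\CO)CC/C=C(\C)CC/C=C(\C)CC[C@H]1C(C)(C)CCC[C@]1(C)O | target |

**Total steps:** 12. **Longest linear sequence:** 8 (1→2→4→6→7→8→14→15→16, counting Steps 1, 2, 3, 4, 5, 10, 11, 12).

**Three steps most likely to fail**
1. **Step 2 (proposed new step).** The double fragmentation could give over-oxidation, or C10 radical/peroxide products with partial epimerisation at C10. Fallback using known chemistry:
   - ketalise the C13 ketone of 2 (glycol, TsOH);
   - dehydrate C8–OH (SOCl2, pyridine) to the Δ8(9) olefin;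
   - ozonolyse (O3, then Me2S) to the C8/C9 diketone;
   - ketalise the less hindered C8 methyl ketone;
   - carry out a Baeyer–Villiger oxidation (CF3CO3H) of the C9 ketone, where tertiary C10 migrates with retention;
   - remove the ketals, then cleave the resulting tertiary levulinate with N2H4·AcOH to give 4.
2. **Step 11, with Step 10.** Pd-hydride removal of the allylic sulfone could shift the alkene (C12=C13 instead of C13=C14) or scramble its geometry. Fallback is a different approach with no sulfones:
   - alkylate the ethyl acetoacetate dianion with 8 and decarboxylate, giving the C13 methyl ketone;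
   - carry out HWE, DIBAL and bromination;
   - repeat the acetoacetate alkylation, HWE and DIBAL cycle once more to reach the C19 allylic alcohol.
3. **Step 7.** SeO2 oxidation of 10 is low-yielding (about 40 %) and can over-oxidise. Fallback to 11 without selenium:
   - form the terminal bromohydrin of 10 (NBS, H2O), then the epoxide (K2CO3);
   - cleave the epoxide with H5IO6 to the aldehyde OHC–CH2CH2–C(Me)=CH–CH2OTBS;
   - carry out E-selective HWE with triethyl 2-phosphonopropionate;
   - reduce the enoate with DIBAL.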